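## Analysis of the target

The target is 3,4,6-tribromo-2-(5-bromo-2-hydroxyphenoxy)phenol, a diaryl ether with no stereocentre and no side chain. Ring B is the tribrominated phenol ring: C1 OH, C2 ether oxygen, C3 Br, C4 Br, C5 H, C6 Br. Ring A is the monobrominated ring: C1' ether oxygen, C2' OH, C5' Br.

The defining feature is the 2,2'-oxydiphenol array HO–C2'–C1'–O–C2–C1–OH, in which each ring carries its free hydroxyl ortho to the shared ether oxygen. This is the pattern left when a one-atom bridge between C2' and C1 of a six-membered ring (C2', C1', O, C2, C1, bridge atom) is replaced by two hydroxyl groups. The route is built on that reading.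

On ring B, C3, C2, C1 and C6 are four adjacent heteroatom-bearing carbons. The C2–O bond lies between C1–OH and C3–Br on an electron-poor, polyhalogenated ring and is the hardest bond to make.

The bromines differ in accessibility. C6 and C4 are ortho and para to the C1 hydroxyl, and C5' is para to the C2' hydroxyl, so a free phenol would direct an electrophile to them. C3–Br is meta to the C1 hydroxyl and cannot be introduced that way; it has to come with a building block.

Sensitive features are the four aryl C–Br bonds (they rule out late cross-coupling and alkyllithium chemistry), two oxidisable phenols, and possible over-bromination at C3'. Under strong base and heat an ortho-hydroxy diaryl ether of this kind can also undergo Smiles migration or close to a brominated dibenzodioxin. The difficulty is regiochemical: which oxygen is arylated, where each bromine goes, and how the two phenols are told apart at the end.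

## Retrosynthetic reasoning

**C4–Br.** The first cut is the C4–Br bond of ring B in 15, leading to tribromide 13. C4 is para to the C1 hydroxyl and both ortho positions (C2, C6) are filled, so electrophilic substitution on ring B can only go there. Removing this bromine also leaves a ring B whose bromines at C3 and C6 are related by a mirror plane through the C1–C2 bond, which makes the key disconnection regiochemically trivial. A ring B aryne already carrying the C4 bromine would be unsymmetrical and only weakly biased, probably toward the wrong carbon. In the forward direction the bromination must prefer C4 of ring B over C3' of ring A; this is arranged by running it on monophenolate 14, in which only the more acidic ring B hydroxyl is ionised.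

**C1–OH and C2'–OH.** Both hydroxyl-bearing carbons of 13 are traced to carbon–boron bonds on one boron atom, in spiro borate 12. There boron bridges C1 of ring B and C2' of ring A and closes a six-membered oxaborin ring with the ether oxygen. One boron atom then stands for both hydroxyls, neither needs a protecting group, and boron-to-oxygen migration is position-specific. The forward oxidation must cleave both aryl–boron bonds without harming phenols or C–Br bonds.

**C2–O and C1–B (key disconnection).** Borate 12 is cut at the two bonds ring B makes to the bridge. This gives the symmetrical aryne 11 and phenolate 10, which carries oxygen on C1' and boron on C2'. An aryne makes the hindered C2–O bond by addition rather than substitution, with no metal catalyst that would have to distinguish four C–Br bonds. Because 11 is symmetric, its two triple-bond carbons are equivalent; the ortho boron in 10 decides which receives oxygen and which receives boron. One operation forms the diaryl ether and fixes both hydroxyl positions, from a precursor with no ring A–ring B bond. The forward reaction must ensure that the aryl anion formed by oxygen addition is captured by the neighbouring boron before anything else happens.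

**Aryne precursor.** Aryne 11 comes from silyl triflate 5, and 5 from phenol 1 through silyl ether 2. Deprotonation at the C–H between oxygen and bromine gives 3, a 1,3-shift of silicon from oxygen to carbon gives 4, and the oxygen is then made into the leaving group. The oxygen of 1 is not retained; it serves to mark the aryne position between the two bromines.

**Boron partner.** Phenolate 10 is the potassium salt of boronate 9, made from iodophenol 6 by exchange of iodine for boron via 7 and 8. Iodine is chosen because it exchanges in preference to bromine.

## Alternatives that were turned down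

**Alternative 1:** the textbook route, cutting only the C2–O bond of ring B by nucleophilic aromatic substitution. The phenolate of A2 would displace the fluoride of A1 (activated by the ortho formyl group) to give aldehyde A3. Baeyer–Villiger oxidation and formate cleavage would give phenol A4, double bromination at C6 and C4 would give A5, and O-demethylation with a strong Lewis acid would give 15. It was turned down for three reasons:
- The key step forms one bond, at a fluoride flanked on both sides, with a phenolate that is itself ortho-substituted; this is the slow case of SNAr and needs hot dipolar aprotic conditions.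
- Neither hydroxyl arrives at the right oxidation level. One comes as a formyl carbon that must be excised and the other as a methyl ether that must be cleaved.
- It is four linear steps, no shorter than the longest linear sequence of the chosen route, and each step does one thing.

It is kept as the reference line and its chemistry is reused in a fallback.

**Alternative 2:** cutting C2–O and C3–Br of ring B together across an aryne. Aryne A7, generated from A6, would take the phenolate of A2 at the carbon next to boron and an electrophilic bromine at the other carbon, giving boronate A8. Oxidation would give A4 and the route would then follow Alternative 1. It was turned down for four reasons: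
- A6 carries boron, triflate and iodine on three adjacent carbons and costs several steps, more than the key step saves.
- The side of addition rests only on the ortho-directing effect of the boryl group, which is established for amine nucleophiles and is opposed by sterics for an ortho-substituted phenolate.
- The bromine source would have to distinguish a transient aryl anion from an electron-rich phenolate present in bulk, so ring bromination of A2 should compete.
- Two further brominations and the demethylation remain.

**Alternative 3:** a biomimetic oxidative coupling that cuts the C1'–O bond on ring A. Two-electron oxidation of A9 (for example with a trivalent iodine oxidant) would be followed by attack of a hydroxyl of A10 at the bromine-bearing ortho carbon, giving racemic dienone A11. Reductive loss of that bromine would re-aromatise to 15 with no protecting groups. It was turned down for four reasons: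
- A10 is not directly accessible, because bromination of the parent catechol fills the 4- and 5-positions first.
- A10 has two different hydroxyls and nothing decides which one adds.
- Oxidised A9 has bromine-bearing ortho and para carbons, and both are open to attack.
- The catechol A10 is more easily oxidised than A9, so the wrong partner is activated, and radical pathways give C–C dimers.

Key step: step 4

Assumption: 2,5-dibromophenol (1) and 5-bromo-2-iodophenol (6) are taken as purchasable; the target is achiral, so no stereocontrol is needed.

## Route

Step 1
Reactants: 1 2,5-dibromophenol
Product: 2 (2,5-dibromophenoxy)trimethylsilane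
Conditions: (Me3Si)2NH (0.6 equiv), neat, 80 °C; volatiles removed in vacuo
Reagents that add atoms: hexamethyldisilazane, C[Si](C)(C)N[Si](C)(C)C
Why: O-silylation of a phenol with a silazane; ammonia is the only by-product, so the crude silyl ether should be usable after evaporation.

Step 2
Reactants: 2 (2,5-dibromophenoxy)trimethylsilane
Product: 5 3,6-dibromo-2-(trimethylsilyl)phenyl trifluoromethanesulfonate, via aryllithium 3 (not isolated), via lithium phenolate 4 (not isolated)
Conditions: LiN(iPr)2 (1.1 equiv), THF, −78 °C; then Tf2O (1.2 equiv), −78 °C → 0 °C
Reagents that add atoms: trifluoromethanesulfonic anhydride, O=S(=O)(OS(=O)(=O)C(F)(F)F)C(F)(F)F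
Why: Directed ortho-lithiation at the one C–H flanked by the silyloxy group and bromine (an amide base avoids bromine–lithium exchange), then anionic 1,3 O→C silyl shift (retro-Brook rearrangement) and O-triflation of the phenolate. This is the standard way to ortho-silylaryl triflates.

Step 3
Reactants: 6 5-bromo-2-iodophenol
Product: 9 5-bromo-2-(4,4,5,5-tetramethyl-1,3,2-dioxaborolan-2-yl)phenol, via magnesium phenolate 7 (not isolated), via aryl Grignard reagent 8 (not isolated)
Conditions: MeMgCl (1.0 equiv), THF, −20 °C; iPrMgCl·LiCl (1.1 equiv), −20 °C → 0 °C; iPrOBpin (1.3 equiv), → rt; dilute aq. HCl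
Reagents that add atoms: 2-isopropoxy-4,4,5,5-tetramethyl-1,3,2-dioxaborolane, CC(C)OB1OC(C)(C)C(C)(C)O1
Why: Deprotonation of the phenol, then iodine–magnesium exchange (C–I exchanges well before C–Br at this temperature) and borylation of the aryl Grignard reagent with an alkoxyboronate.

Step 4
Reactants: 5 3,6-dibromo-2-(trimethylsilyl)phenyl trifluoromethanesulfonate; 9 5-bromo-2-(4,4,5,5-tetramethyl-1,3,2-dioxaborolan-2-yl)phenol
Product: 13 3,6-dibromo-2-(5-bromo-2-hydroxyphenoxy)phenol, via potassium phenolate 10 (not isolated), via 3,6-dibromobenzyne 11 (not isolated), via spiro borate 12 (not isolated)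
Conditions: 9, KH (1.0 equiv), 18-crown-6, THF, 0 °C; then 5 (1.2 equiv), KF (2.5 equiv), 0 °C → rt; then 30% H2O2, aq. NaHCO3, 0 °C → rt
Reagents that add atoms: hydrogen peroxide, OO
Why: Proposed new method: fluoride removes the silyl group of 5 and triflate leaves to give aryne 11; the oxygen of the crown-separated phenolate 10 adds to one aryne carbon, and the resulting aryl anion, held next to the pinacol boronate, adds to the vacant p orbital of boron to close the six-membered oxaborin ring of borate 12 (closure by C1–B bond formation onto a tethered trigonal electrophile, all tether atoms sp2 and coplanar, so unstrained), after which peroxide moves both aryl groups from boron to oxygen at the same carbons. The closest known reaction type is the fluoride-induced annulation of arynes with ortho-ester phenolates (xanthone formation from salicylates), where the same aryl anion is caught by the neighbouring carbonyl; a boronate ester as the internal trap is the untested element. No stereocentre is formed. No regiocontrol is needed on ring B because 11 is C2v-symmetric, with both aryne carbons flanked by bromine, so the tether alone decides that oxygen ends on C2 and boron (later OH) on C1; on ring A the positions are already fixed in 9. The step does need O-arylation rather than C-arylation of the phenolate, which the potassium–crown ion pair should favour. It also needs boron capture to be faster than protonation or loss of the adjacent bromide; the phenolate is preformed with KH so that no O–H is present, and the capture is intramolecular. The four C–Br bonds should survive because no transition metal and no alkyllithium is present.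

Step 5
Reactants: 13 3,6-dibromo-2-(5-bromo-2-hydroxyphenoxy)phenol
Product: 15 3,4,6-tribromo-2-(5-bromo-2-hydroxyphenoxy)phenol, via monosodium phenolate 14 (not isolated)
Conditions: NaOMe (1.0 equiv), MeOH–THF, −40 °C; NBS (1.0 equiv), −40 °C → 0 °C; aq. HCl work-up
Reagents that add atoms: N-bromosuccinimide, O=C1CCC(=O)N1Br
Why: Electrophilic aromatic bromination under phenolate control. The ring B hydroxyl (ortho Br, meta Br, ortho aryloxy) is expected to be about two pKa units more acidic than the ring A hydroxyl, so one equivalent of base ionises ring B, and a phenolate reacts far faster than a neutral phenol. On ring B only C4 (para to O−) is open, since C2 and C6 are blocked.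

## Compound list

1 | 2,5-dibromophenol | Oc1cc(Br)ccc1Br | starting material
2 | (2,5-dibromophenoxy)trimethylsilane | C[Si](C)(C)Oc1cc(Br)ccc1Br | intermediate
3 | [3,6-dibromo-2-(trimethylsilyloxy)phenyl]lithium | [Li]c1c(Br)ccc(Br)c1O[Si](C)(C)C | intermediate
4 | lithium 3,6-dibromo-2-(trimethylsilyl)phenolate | [Li+].[O-]c1c(Br)ccc(Br)c1[Si](C)(C)C | intermediate
5 | 3,6-dibromo-2-(trimethylsilyl)phenyl trifluoromethanesulfonate | C[Si](C)(C)c1c(Br)ccc(Br)c1OS(=O)(=O)C(F)(F)F | intermediate
6 | 5-bromo-2-iodophenol | Oc1cc(Br)ccc1I | starting material
7 | chloromagnesium 5-bromo-2-iodophenolate | Cl[Mg]Oc1cc(Br)ccc1I | intermediate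
8 | [4-bromo-2-(chloromagnesiooxy)phenyl]magnesium chloride | Cl[Mg]Oc1cc(Br)ccc1[Mg]Cl | intermediate
9 | 5-bromo-2-(4,4,5,5-tetramethyl-1,3,2-dioxaborolan-2-yl)phenol | CC1(C)OB(OC1(C)C)c1ccc(Br)cc1O | intermediate
10 | potassium 5-bromo-2-(4,4,5,5-tetramethyl-1,3,2-dioxaborolan-2-yl)phenolate | [K+].[O-]c1cc(Br)ccc1B1OC(C)(C)C(C)(C)O1 | intermediate
11 | 3,6-dibromobenzyne (1,4-dibromo-2,3-didehydrobenzene) | BrC1=CC=C(Br)C#C1 | intermediate
12 | potassium 1',4',7'-tribromo-4,4,5,5-tetramethylspiro[1,3,2-dioxaborolane-2,10'-phenoxaborin]-2-uide (spiro borate; boron bridges C1 of ring B and C2' of ring A) | [K+].CC1(C)O[B-]2(OC1(C)C)c1ccc(Br)cc1Oc1c(Br)ccc(Br)c12 | intermediate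
13 | 3,6-dibromo-2-(5-bromo-2-hydroxyphenoxy)phenol | Oc1ccc(Br)cc1Oc1c(O)c(Br)ccc1Br | intermediate
14 | sodium 3,6-dibromo-2-(5-bromo-2-hydroxyphenoxy)phenolate | [Na+].[O-]c1c(Br)ccc(Br)c1Oc1cc(Br)ccc1O | intermediate
15 | 3,4,6-tribromo-2-(5-bromo-2-hydroxyphenoxy)phenol | Oc1ccc(Br)cc1Oc1c(O)c(Br)cc(Br)c1Br | target

## Step count and least certain steps

Total step count: 5. Longest linear sequence: 4 (steps 1, 2, 4, 5); step 3 prepares the second partner for the convergent step 4.

**Step 4 (key step, proposed new method).** Three processes could divert the aryl anion before it reaches boron: protonation, loss of the adjacent bromide to form a second aryne, and slowing of the capture by reversible fluoride binding at boron. C-arylation of the phenolate instead of O-arylation is a further risk. The fallback uses only known reaction types, sets out from 6 and returns at 13. The phenolate of 6 displaces the activated fluoride of commercial 3,6-dibromo-2-fluorobenzaldehyde (K2CO3, DMF) to give 3,6-dibromo-2-(5-bromo-2-iodophenoxy)benzaldehyde F1. Baeyer–Villiger oxidation with mCPBA gives 3,6-dibromo-2-(5-bromo-2-iodophenoxy)phenyl formate F2, which is cleaved without isolation (K2CO3, MeOH) to 3,6-dibromo-2-(5-bromo-2-iodophenoxy)phenol F3. Deprotonation (MeMgCl), iodine–magnesium exchange (iPrMgCl·LiCl) and B(OMe)3 give [4-bromo-2-(3,6-dibromo-2-hydroxyphenoxy)phenyl]boronic acid F4, which is oxidised in the same flask with H2O2 to 13.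

**Step 5.** Site selectivity could be lost through bromination at C3' of ring A, either because proton exchange puts the charge on the ring A oxygen or because the neutral-phenol pathway competes; over-bromination is the related risk. The fallback replaces ionisation control by a protecting group, sets out from 13 and returns at 15. Silylation of the neutral, less hindered and more nucleophilic ring A hydroxyl (iPr3SiOTf, 1.0 equiv, 2,6-lutidine, CH2Cl2, −78 °C) should give 3,6-dibromo-2-{5-bromo-2-[tri(propan-2-yl)silyloxy]phenoxy}phenol F5. NBS then brominates the only free phenol para to its hydroxyl to give 3,4,6-tribromo-2-{5-bromo-2-[tri(propan-2-yl)silyloxy]phenoxy}phenol F6, and Bu4NF removes the silyl group to give 15.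

**Step 2.** Aryllithium 3 sits ortho to bromine, so it could lose LiBr before the silyl shift; bromine migration around the ring and attack of the amide base at silicon are the other risks. The fallback never lets a free aryllithium accumulate, sets out from 1 and returns at 5. Phenol 1 and isopropyl isocyanate (cat. Et3N) give 2,5-dibromophenyl N-(propan-2-yl)carbamate F7. Treatment with LiN(iPr)2 in the presence of Me3SiCl (in situ quench, THF, −78 °C) gives 3,6-dibromo-2-(trimethylsilyl)phenyl N-(propan-2-yl)carbamate F8 after work-up. The carbamate is cleaved with Et2NH and DBU, and the phenolate is triflated with PhNTf2 in the same flask to give 5.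

**Step 3.** Competing bromine–magnesium exchange, or protodeboronation of the ortho-hydroxy boronate during work-up, could lower the return. The fallback changes the reaction type: Miyaura borylation of 6 with B2pin2 (PdCl2(dppf), KOAc, dioxane, 80 °C), in which the catalyst inserts into C–I before C–Br, gives 9 directly. It sets out from 6, returns at 9 and makes no new compound (F0).

## Further compounds

F1 | step 4 | 3,6-dibromo-2-(5-bromo-2-iodophenoxy)benzaldehyde | O=Cc1c(Br)ccc(Br)c1Oc1cc(Br)ccc1I
F2 | step 4 | 3,6-dibromo-2-(5-bromo-2-iodophenoxy)phenyl formate | O=COc1c(Br)ccc(Br)c1Oc1cc(Br)ccc1I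
F3 | step 4 | 3,6-dibromo-2-(5-bromo-2-iodophenoxy)phenol | Oc1c(Br)ccc(Br)c1Oc1cc(Br)ccc1I
F4 | step 4 | [4-bromo-2-(3,6-dibromo-2-hydroxyphenoxy)phenyl]boronic acid | OB(O)c1ccc(Br)cc1Oc1c(O)c(Br)ccc1Br
F5 | step 5 | 3,6-dibromo-2-{5-bromo-2-[tri(propan-2-yl)silyloxy]phenoxy}phenol | CC(C)[Si](Oc1ccc(Br)cc1Oc1c(O)c(Br)ccc1Br)(C(C)C)C(C)C
F6 | step 5 | 3,4,6-tribromo-2-{5-bromo-2-[tri(propan-2-yl)silyloxy]phenoxy}phenol | CC(C)[Si](Oc1ccc(Br)cc1Oc1c(O)c(Br)cc(Br)c1Br)(C(C)C)C(C)C
F7 | step 2 | 2,5-dibromophenyl N-(propan-2-yl)carbamate | CC(C)NC(=O)Oc1cc(Br)ccc1Br
F8 | step 2 | 3,6-dibromo-2-(trimethylsilyl)phenyl N-(propan-2-yl)carbamate | CC(C)NC(=O)Oc1c([Si](C)(C)C)c(Br)ccc1Br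
F0 | step 3 | none | none
A1 | alternative 1 | 3-bromo-2-fluorobenzaldehyde | O=Cc1cccc(Br)c1F
A2 | alternative 1 | 5-bromo-2-methoxyphenol | COc1ccc(Br)cc1O
A3 | alternative 1 | 3-bromo-2-(5-bromo-2-methoxyphenoxy)benzaldehyde | COc1ccc(Br)cc1Oc1c(C=O)cccc1Br
A4 | alternative 1 | 3-bromo-2-(5-bromo-2-methoxyphenoxy)phenol | COc1ccc(Br)cc1Oc1c(O)cccc1Br
A5 | alternative 1 | 3,4,6-tribromo-2-(5-bromo-2-methoxyphenoxy)phenol | COc1ccc(Br)cc1Oc1c(O)c(Br)cc(Br)c1Br
A6 | alternative 2 | 2-iodo-6-(4,4,5,5-tetramethyl-1,3,2-dioxaborolan-2-yl)phenyl trifluoromethanesulfonate | CC1(C)OB(OC1(C)C)c1cccc(I)c1OS(=O)(=O)C(F)(F)F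
A7 | alternative 2 | 2-(2,3-didehydrophenyl)-4,4,5,5-tetramethyl-1,3,2-dioxaborolane (3-borylbenzyne) | CC1(C)OB(OC1(C)C)C1=CC=CC#C1
A8 | alternative 2 | 2-[3-bromo-2-(5-bromo-2-methoxyphenoxy)phenyl]-4,4,5,5-tetramethyl-1,3,2-dioxaborolane | COc1ccc(Br)cc1Oc1c(Br)cccc1B1OC(C)(C)C(C)(C)O1
A9 | alternative 3 | 2,4-dibromophenol | Oc1ccc(Br)cc1Br
A10 | alternative 3 | 3,4,6-tribromobenzene-1,2-diol | Oc1c(O)c(Br)cc(Br)c1Br
A11 | alternative 3 | 4,6-dibromo-6-(2,3,5-tribromo-6-hydroxyphenoxy)cyclohexa-2,4-dien-1-one (racemic) | O=C1C=CC(Br)=CC1(Br)Oc1c(O)c(Br)cc(Br)c1Br
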